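**Retrosynthetic overview**

1. The strategy rests on the C4'(Cl)(CH3)–C5'(H)(Br)–C6'H2 segment of the carbocycle (ring atoms C1'–C6', C1' bonded to oxane C6). Its trans Br/Cl pair is the anti adduct of BrCl to a Z-trisubstituted C4'=C5' alkene whose C6' is a carbinol carbon, so it can be set on an open chain by catalyst control.
2. Last disconnections: C1'–H/C6'–H (face-selective hydrogenation of a C1'=C6' alkene), then C1'=C6' by ring-closing metathesis of a diene that already carries all three halogens.
3. The diene comes from Z-allylic alcohol 17 (bromochlorination, oxidation, methylenation). Alcohol 17 comes from oxanyl butadiene 12 and (Z)-3-iodobut-2-en-1-ol by hydroboration and B-alkyl Suzuki coupling (C3'–C4' bond).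
4. The oxane (O1, C2–C6) is closed by solvolytic bromoetherification of bromochloro diol 8. C3–Br comes from bromochlorination of prenol, C6 from asymmetric epoxidation, and the two halves are joined at C4–C5 by triflate alkylation.
5. Ring order: oxane first (step 6), carbocycle last (step 15).

Key step: step 15

Remark (assumption): the Schiff-base ligand is taken to choose the alkene face from the position of the carbinol alone, so steps 1 and 12 need opposite antipodes of the ligand. The locants O1, C2 (CMe2), C3 (CHBr), C4, C5, C6 (oxane) and C1'–C6' (carbocycle) are also used for the open-chain precursors.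

**Route**

Step 1
Reactants: 1 3-methylbut-2-en-1-ol (prenol)
Product: 2 (2R)-2-bromo-3-chloro-3-methylbutan-1-ol
Conditions: NBS, ClTi(OiPr)3, chiral tridentate O,N,O Schiff-base ligand (20 mol%), hexane, −20 °C
Reagents that add atoms: N-bromosuccinimide O=C1CCC(=O)N1Br; chlorotitanium triisopropoxide CC(C)O[Ti](Cl)(OC(C)C)OC(C)C
Why: Catalytic enantioselective bromochlorination of an allylic alcohol: on the ligand-bound titanium alkoxide NBS forms the bromonium ion on one alkene face and titanium-bound chloride opens it anti at the distal, fully substituted carbon, so the single C–Br stereocentre (R, the later oxane C3) is set by the catalyst.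

Step 2
Reactants: 2 (2R)-2-bromo-3-chloro-3-methylbutan-1-ol
Product: 3 (2R)-2-bromo-3-chloro-3-methylbutyl trifluoromethanesulfonate
Conditions: Tf2O, 2,6-lutidine, CH2Cl2, −78 °C, used crude
Reagents that add atoms: trifluoromethanesulfonic anhydride O=S(=O)(OS(=O)(=O)C(F)(F)F)C(F)(F)F
Why: O-Sulfonylation of the primary alcohol under cold, weakly basic conditions gives the leaving group needed for a fast SN2 reaction at a β-branched carbon and does not touch the C–Br centre.

Step 3
Reactants: 3 (2R)-2-bromo-3-chloro-3-methylbutyl trifluoromethanesulfonate; 4 2-methylprop-2-en-1-ol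
Product: 6 (5R)-5-bromo-6-chloro-6-methyl-2-methylideneheptan-1-ol, via dilithiated methallyl alcohol 5 (not isolated)
Conditions: 4, n-BuLi (2.1 equiv per 4), TMEDA, Et2O–hexane, 0 °C to rt; then added to 3, THF, −78 °C
Reagents that add atoms: none
Why: C-Alkylation of the allyllithium-type dianion of methallyl alcohol by SN2 displacement of the primary triflate forms the C4–C5 bond and should outrun E2 elimination and halogen–metal exchange at −78 °C, leaving the bromochloride stereocentre unchanged.

Step 4
Reactants: 6 (5R)-5-bromo-6-chloro-6-methyl-2-methylideneheptan-1-ol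
Product: 7 [(2S)-2-[(3R)-3-bromo-4-chloro-4-methylpentyl]oxiran-2-yl]methanol
Conditions: Ti(OiPr)4 (10 mol%), L-(+)-diethyl tartrate (12 mol%), t-BuOOH, 4 Å molecular sieves, CH2Cl2, −20 °C
Reagents that add atoms: tert-butyl hydroperoxide CC(C)(C)OO
Why: Katsuki–Sharpless asymmetric epoxidation of a 2-substituted allylic alcohol: the L-(+)-tartrate titanium complex delivers oxygen to the face that gives the (2S)-oxirane (the sense known for 2-methylallyl alcohol), so the later oxane C6 is set by the catalyst, and the anhydrous medium does not ionise the tertiary chloride.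

Step 5
Reactants: 7 [(2S)-2-[(3R)-3-bromo-4-chloro-4-methylpentyl]oxiran-2-yl]methanol
Product: 8 (2S,5R)-5-bromo-6-chloro-2,6-dimethylheptane-1,2-diol
Conditions: LiBH4, Ti(OiPr)4, THF, 0 °C to rt
Reagents that add atoms: none
Why: Titanium-assisted regioselective reductive opening of a 2,3-epoxy alcohol: hydride attacks the unsubstituted oxirane CH2, the C–O bond at the quaternary carbon stays intact so its configuration is retained, and borohydride at this temperature should leave the secondary bromide and the tertiary chloride alone.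

Step 6
Reactants: 8 (2S,5R)-5-bromo-6-chloro-2,6-dimethylheptane-1,2-diol
Product: 9 [(2S,5R)-5-bromo-2,6,6-trimethyloxan-2-yl]methanol
Conditions: (CF3)2CHOH, NaHCO3, 0 °C to rt
Reagents that add atoms: none
Why: Enantiospecific solvolytic bromoetherification of a vicinal bromochloride: the tertiary C–Cl bond ionises with participation of the neighbouring bromine, and the tertiary hydroxyl opens the bromonium ion at the tertiary carbon (6-endo, Markovnikov), so the oxane closes with retention at the C–Br carbon, whereas the primary hydroxyl would need a seven-membered ring.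

Step 7
Reactants: 9 [(2S,5R)-5-bromo-2,6,6-trimethyloxan-2-yl]methanol
Product: 10 (2S,5R)-5-bromo-2,6,6-trimethyloxane-2-carbaldehyde
Conditions: Dess–Martin periodinane, CH2Cl2, 0 °C to rt
Reagents that add atoms: none
Why: Dess–Martin oxidation of the neopentyl-type primary alcohol gives an aldehyde that has no α-hydrogen and therefore cannot epimerise.

Step 8
Reactants: 10 (2S,5R)-5-bromo-2,6,6-trimethyloxane-2-carbaldehyde
Product: 11 (3R,6S)-3-bromo-6-ethynyl-2,2,6-trimethyloxane
Conditions: dimethyl (1-diazo-2-oxopropyl)phosphonate, K2CO3, MeOH, 0 °C to rt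
Reagents that add atoms: dimethyl (1-diazo-2-oxopropyl)phosphonate COP(=O)(OC)C(=[N+]=[N-])C(C)=O
Why: Seyferth–Gilbert homologation in the Ohira–Bestmann variant converts the non-enolisable aldehyde into the terminal alkyne under mild carbonate conditions that a hindered secondary bromide tolerates.

Step 9
Reactants: 11 (3R,6S)-3-bromo-6-ethynyl-2,2,6-trimethyloxane
Product: 12 (3R,6S)-3-bromo-6-(buta-1,3-dien-2-yl)-2,2,6-trimethyloxane
Conditions: ethene (1 atm), second-generation Grubbs catalyst RuCl2(H2IMes)(PCy3)(=CHPh) (5 mol%), toluene, 80 °C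
Reagents that add atoms: ethene C=C
Why: Enyne cross-metathesis of a terminal alkyne with ethene gives the 2-substituted buta-1,3-diene, which installs the C1' methylidene and the C2'=C3' vinyl group in one operation.

Step 10
Reactants: 13 but-2-yn-1-ol
Product: 15 (2Z)-3-iodobut-2-en-1-ol, via cyclic alkenylalanate 14 (not isolated)
Conditions: NaAlH2(OCH2CH2OMe)2, THF, 0 °C to rt; then I2, −78 °C
Reagents that add atoms: iodine II
Why: Hydroxyl-directed trans-hydroalumination of the propargylic alcohol places aluminium on C3 cis to the carbinol carbon, and iodinolysis with retention gives the Z-iodoalkene.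

Step 11
Reactants: 12 (3R,6S)-3-bromo-6-(buta-1,3-dien-2-yl)-2,2,6-trimethyloxane; 15 (2Z)-3-iodobut-2-en-1-ol
Product: 17 (2Z)-6-[(2S,5R)-5-bromo-2,6,6-trimethyloxan-2-yl]-3-methylhepta-2,6-dien-1-ol, via B-alkyl-9-BBN adduct 16 (not isolated)
Conditions: 9-BBN-H, THF, 0 °C to rt; then 15, PdCl2(dppf) (5 mol%), AsPh3, Cs2CO3, DMF–H2O, rt
Reagents that add atoms: none
Why: 9-BBN adds to the unhindered vinyl group of the diene with boron on the terminal C3' (not to the alkene flanked by the quaternary C6), and the B-alkyl Suzuki–Miyaura coupling with the iodoalkene proceeds with retention of geometry, so the Z-allylic alcohol is obtained without protecting groups.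

Step 12
Reactants: 17 (2Z)-6-[(2S,5R)-5-bromo-2,6,6-trimethyloxan-2-yl]-3-methylhepta-2,6-dien-1-ol
Product: 18 (2S,3S)-2-bromo-6-[(2S,5R)-5-bromo-2,6,6-trimethyloxan-2-yl]-3-chloro-3-methylhept-6-en-1-ol
Conditions: NBS, ClTi(OiPr)3, antipode of the Schiff-base ligand of step 1 (20–30 mol%), hexane–CH2Cl2, −20 °C
Reagents that add atoms: N-bromosuccinimide O=C1CCC(=O)N1Br; chlorotitanium triisopropoxide CC(C)O[Ti](Cl)(OC(C)C)OC(C)C
Why: The same catalytic enantioselective bromochlorination on the Z-allylic alcohol: anti addition with bromine at C5' (next to the carbinol) and chloride at the distal C4' sets both centres (4'S,5'S) under catalyst control, and only the titanium-bound allylic alkene reacts, not the 1,1-disubstituted one.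

Step 13
Reactants: 18 (2S,3S)-2-bromo-6-[(2S,5R)-5-bromo-2,6,6-trimethyloxan-2-yl]-3-chloro-3-methylhept-6-en-1-ol
Product: 19 (2S,3S)-2-bromo-6-[(2S,5R)-5-bromo-2,6,6-trimethyloxan-2-yl]-3-chloro-3-methylhept-6-enal
Conditions: Dess–Martin periodinane, CH2Cl2, 0 °C; used at once
Reagents that add atoms: none
Why: Dess–Martin oxidation under non-basic conditions gives the α-bromo aldehyde without enolisation, and it is carried on crude to avoid epimerisation at C5'.

Step 14
Reactants: 19 (2S,3S)-2-bromo-6-[(2S,5R)-5-bromo-2,6,6-trimethyloxan-2-yl]-3-chloro-3-methylhept-6-enal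
Product: 20 (3R,6S)-3-bromo-6-[(5S,6S)-6-bromo-5-chloro-5-methylocta-1,7-dien-2-yl]-2,2,6-trimethyloxane
Conditions: Ph3PCH3Br, KN(SiMe3)2, THF, 0 °C; then 19, −78 °C to 0 °C
Reagents that add atoms: methyltriphenylphosphonium bromide C[P+](c1ccccc1)(c1ccccc1)c1ccccc1.[Br-]
Why: Wittig methylenation with the non-stabilised ylide at −78 °C should add to the aldehyde faster than it deprotonates C5', as in olefinations of α,β-dihalo aldehydes, and gives the vinyl group on C5'.

Step 15
Reactants: 20 (3R,6S)-3-bromo-6-[(5S,6S)-6-bromo-5-chloro-5-methylocta-1,7-dien-2-yl]-2,2,6-trimethyloxane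
Product: 21 (3R,6S)-3-bromo-6-[(3S,4S)-3-bromo-4-chloro-4-methylcyclohex-1-en-1-yl]-2,2,6-trimethyloxane
Conditions: second-generation Grubbs catalyst RuCl2(H2IMes)(PCy3)(=CHPh) (10 mol%, in portions), toluene (0.005 M), 80 °C, argon sparge
Reagents that add atoms: none
Why: Ring-closing olefin metathesis by the Chauvin mechanism: the ruthenium benzylidene exchanges onto the monosubstituted C6'=CH2 alkene, the new alkylidene adds intramolecularly across the 1,1-disubstituted C1'=CH2 alkene to a ruthenacyclobutane, and cycloreversion releases the cyclohexene and Ru=CH2, which leaves as ethene. The closest known reaction type is ring-closing metathesis of a 1,1-disubstituted with a monosubstituted alkene to a 1-substituted cyclohexene in the presence of alkyl and allyl halides. The six-membered carbocycle closes by formation of the endocyclic, trisubstituted C1'=C6' double bond, with all three halogens already in place. No stereocentre is formed, and C4' and C5' are not touched because the neutral catalyst ionises neither the tertiary chloride nor the allylic bromide. The step needs cyclisation to win over oligomerisation and over allylic shift of the C5' bromine: the 1,1-disubstituted alkene cannot homodimerise, the fully substituted C4' in the tether favours the folded conformer, and high dilution with removal of ethene supports closure. The hindrance of the alkene on C1', which sits next to the quaternary C6, is the main risk.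

Step 16
Reactants: 21 (3R,6S)-3-bromo-6-[(3S,4S)-3-bromo-4-chloro-4-methylcyclohex-1-en-1-yl]-2,2,6-trimethyloxane
Product: 22 caespitane, (3R,6S)-3-bromo-6-[(1S,3S,4S)-3-bromo-4-chloro-4-methylcyclohexyl]-2,2,6-trimethyloxane
Conditions: Mn(dpm)3 (10 mol%; dpm = 2,2,6,6-tetramethylheptane-3,5-dionate), PhSiH3, t-BuOOH, i-PrOH, rt
Reagents that add atoms: none
Why: Hydrogen-atom-transfer hydrogenation of Mukaiyama type: the manganese hydride gives H to C6', and the tertiary C1' radical takes the second hydrogen axially in the chair with Br and Cl equatorial, on the face away from the C5' bromine, because the alternative axial approach is syn to an axial bromine; the oxanyl group therefore ends equatorial and cis to Br (1'S), and alkyl halides should survive these radical conditions.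

**Compound list**

1 | 3-methylbut-2-en-1-ol (prenol) | CC(C)=CCO | starting material
2 | (2R)-2-bromo-3-chloro-3-methylbutan-1-ol | CC(C)(Cl)[C@H](Br)CO | intermediate
3 | (2R)-2-bromo-3-chloro-3-methylbutyl trifluoromethanesulfonate | CC(C)(Cl)[C@H](Br)COS(=O)(=O)C(F)(F)F | intermediate
4 | 2-methylprop-2-en-1-ol | CC(=C)CO | starting material
5 | dilithiated methallyl alcohol (lithium 2-(lithiomethyl)prop-2-en-1-olate) | [Li]CC(=C)CO[Li] | intermediate
6 | (5R)-5-bromo-6-chloro-6-methyl-2-methylideneheptan-1-ol | CC(C)(Cl)[C@H](Br)CCC(=C)CO | intermediate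
7 | [(2S)-2-[(3R)-3-bromo-4-chloro-4-methylpentyl]oxiran-2-yl]methanol | CC(C)(Cl)[C@H](Br)CC[C@]1(CO)CO1 | intermediate
8 | (2S,5R)-5-bromo-6-chloro-2,6-dimethylheptane-1,2-diol | CC(C)(Cl)[C@H](Br)CC[C@](C)(O)CO | intermediate
9 | [(2S,5R)-5-bromo-2,6,6-trimethyloxan-2-yl]methanol | CC1(C)O[C@](C)(CO)CC[C@H]1Br | intermediate
10 | (2S,5R)-5-bromo-2,6,6-trimethyloxane-2-carbaldehyde | CC1(C)O[C@](C)(C=O)CC[C@H]1Br | intermediate
11 | (3R,6S)-3-bromo-6-ethynyl-2,2,6-trimethyloxane | CC1(C)O[C@](C)(C#C)CC[C@H]1Br | intermediate
12 | (3R,6S)-3-bromo-6-(buta-1,3-dien-2-yl)-2,2,6-trimethyloxane | CC1(C)O[C@](C)(C(=C)C=C)CC[C@H]1Br | intermediate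
13 | but-2-yn-1-ol | CC#CCO | starting material
14 | cyclic alkenylalanate, sodium 2,2-bis(2-methoxyethoxy)-3-methyl-2,5-dihydro-1,2-oxaaluminol-2-uide | CC1=CCO[Al-]1(OCCOC)OCCOC.[Na+] | intermediate
15 | (2Z)-3-iodobut-2-en-1-ol | C/C(I)=C/CO | intermediate
16 | B-alkyl-9-BBN adduct, 9-{3-[(2S,5R)-5-bromo-2,6,6-trimethyloxan-2-yl]but-3-en-1-yl}-9-borabicyclo[3.3.1]nonane | CC1(C)O[C@](C)(C(=C)CCB2C3CCCC2CCC3)CC[C@H]1Br | intermediate
17 | (2Z)-6-[(2S,5R)-5-bromo-2,6,6-trimethyloxan-2-yl]-3-methylhepta-2,6-dien-1-ol | CC1(C)O[C@](C)(C(=C)CC/C(C)=C\CO)CC[C@H]1Br | intermediate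
18 | (2S,3S)-2-bromo-6-[(2S,5R)-5-bromo-2,6,6-trimethyloxan-2-yl]-3-chloro-3-methylhept-6-en-1-ol | CC1(C)O[C@](C)(C(=C)CC[C@](C)(Cl)[C@@H](Br)CO)CC[C@H]1Br | intermediate
19 | (2S,3S)-2-bromo-6-[(2S,5R)-5-bromo-2,6,6-trimethyloxan-2-yl]-3-chloro-3-methylhept-6-enal | CC1(C)O[C@](C)(C(=C)CC[C@](C)(Cl)[C@@H](Br)C=O)CC[C@H]1Br | intermediate
20 | (3R,6S)-3-bromo-6-[(5S,6S)-6-bromo-5-chloro-5-methylocta-1,7-dien-2-yl]-2,2,6-trimethyloxane | CC1(C)O[C@](C)(C(=C)CC[C@](C)(Cl)[C@@H](Br)C=C)CC[C@H]1Br | intermediate
21 | (3R,6S)-3-bromo-6-[(3S,4S)-3-bromo-4-chloro-4-methylcyclohex-1-en-1-yl]-2,2,6-trimethyloxane | CC1(C)O[C@](C)(C2=C[C@H](Br)[C@@](C)(Cl)CC2)CC[C@H]1Br | intermediate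
22 | caespitane, (3R,6S)-3-bromo-6-[(1S,3S,4S)-3-bromo-4-chloro-4-methylcyclohexyl]-2,2,6-trimethyloxane | CC1(C)O[C@](C)([C@H]2CC[C@](C)(Cl)[C@@H](Br)C2)CC[C@H]1Br | target

**Step count**

Total: 16 steps. Longest linear sequence: 15 steps (steps 1–9 and 11–16, from prenol); step 10 is a one-step side branch.

**Steps most likely to fail**

1. Step 15 (ring-closing metathesis). The alkylidene may form only slowly at the vinyl group beside the C–Br centre and close slowly onto the hindered alkene at C1', so that catalyst decay and oligomerisation take over. The fallback is a relay ring-closing metathesis and sets out from aldehyde 19. A Wittig reaction with the ylide from (hex-5-en-1-yl)triphenylphosphonium bromide and KN(SiMe3)2 (THF, −78 °C) should give the relay triene (3R,6S)-3-bromo-6-[(5S,6S,7Z)-6-bromo-5-chloro-5-methyltrideca-1,7,12-trien-2-yl]-2,2,6-trimethyloxane F1. With the same ruthenium catalyst the metal loads at the unhindered terminal alkene, expels cyclopentene and is thereby placed on C6' intramolecularly, after which it closes onto C1'. The fallback comes back to the route at 21.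

2. Step 16 (reduction of the C1'=C6' alkene). Hydrogen transfer to the C1' radical may show poor facial selectivity, or the allylic C5' bromine may be lost by reduction or allylic shift under the radical conditions. The fallback sets out from 21 and uses diimide, generated from 2-nitrobenzenesulfonylhydrazide and Et3N in CH2Cl2 at rt. Diimide transfers both hydrogens in one concerted syn step to the face anti to the C5' bromine and the C4' methyl group, without radical or metal hydride intermediates. It comes back at 22 and makes no new compound (entered as F0).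

3. Step 14 (methylenation of the α-bromo aldehyde). The basic ylide may deprotonate C5', which leads to epimerisation or to loss of chloride from C4' by elimination. The fallback is a Peterson olefination in two non-basic stages and sets out from 19. Addition of Me3SiCH2MgCl in the presence of CeCl3 (THF, −78 °C) should give the β-hydroxysilane (3S,4S)-3-bromo-7-[(2S,5R)-5-bromo-2,6,6-trimethyloxan-2-yl]-4-chloro-4-methyl-1-(trimethylsilyl)oct-7-en-2-ol F2, as a mixture at the carbinol carbon. Acid-promoted anti elimination (catalytic H2SO4 in THF, 0 °C) then gives the alkene, and the fallback comes back at 20.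

**Further compounds**

F1 | step 15 | (3R,6S)-3-bromo-6-[(5S,6S,7Z)-6-bromo-5-chloro-5-methyltrideca-1,7,12-trien-2-yl]-2,2,6-trimethyloxane | CC1(C)O[C@](C)(C(=C)CC[C@](C)(Cl)[C@@H](Br)/C=C\CCCC=C)CC[C@H]1Br
F0 | step 16 | none | none
F2 | step 14 | (3S,4S)-3-bromo-7-[(2S,5R)-5-bromo-2,6,6-trimethyloxan-2-yl]-4-chloro-4-methyl-1-(trimethylsilyl)oct-7-en-2-ol | CC1(C)O[C@](C)(C(=C)CC[C@](C)(Cl)[C@@H](Br)C(O)C[Si](C)(C)C)CC[C@H]1Br
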